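## Structural features

The target is a (2S)-flavanone, C25H28O6. Ring A (C4a–C8a) carries hydroxyls at C5 and C7 and a prenyl group at C6 between them. It is fused through C4a–C8a to the pyranone ring C (O1, C2, C3, C4). Ring B sits on C2 and carries hydroxyls at C3' and C4' and a prenyl group at C5'.

C2 is the only stereocentre. It is benzylic, bears O1 and lies β to the C4 ketone across the C3 methylene. It has no stereochemical neighbour, but it can be lost by base-induced ring opening to the 2'-hydroxychalcone.

The fragile groups are the two trisubstituted prenyl olefins, the air-sensitive catechol of ring B, and the electron-rich ring A. Hydrogenation is excluded, and acid can add a neighbouring phenol across a prenyl olefin to give a 2,2-dimethylchroman. The free C8 position of ring A is a strong carbon nucleophile.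

Two problems define the synthesis. The first is the absolute configuration at C2. The second is the regiochemistry of ring A: the oxygens on C5 and C8a are both ortho to C4a, and which of them becomes O1 decides between a 6-prenyl and an 8-prenyl flavanone. A third, practical demand is a protecting-group set for four phenols that comes off without damage to the prenyl groups.

The key step exploits the fact that O1 and C4 are attached to adjacent ring A carbons (C8a and C4a). O1=C8a–C4a=C4 is therefore an ortho-quinone methide, and the remaining C2–C3 unit with its aryl group on C2 is a styrene.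

## Logic of the disconnections

**20 to 19.** Four O–CH2 acetal bonds are cut, on the oxygens at C5, C7, C3' and C4'. The free phenols would not survive the organolithium steps, and free phenols in the cycloaddition would offer a second ortho oxygen for ring closure and extra nucleophiles. One kind of protecting group allows a single final operation. The forward step must cleave four acetals without cyclising either prenyl group onto its neighbouring phenol and without opening ring C.

**19 to 18 to 17.** No skeletal bond is cut. The C4 ketone is traced back to the C4 alcohol and then to the C4 methyl ether, which is the oxidation level the cycloaddition delivers. The gain is the link to a cycloadduct in which C4 is only a handle. The forward steps must ionise C4 without elimination towards C3 or arylation by ring A, and must oxidise under non-acidic conditions. The C4 configuration is irrelevant.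

**17 to 8, 13 and 14.** C3–C4 and O1–C2 are cut, which opens ring C into the heterodiene O1=C8a–C4a=C4 (from 8, with its C4 oxygen supplied by 14) and the two-carbon unit C2=C3 (13). This is the convergent cut: two arenes of similar size are joined while the ring, two bonds and the C2 stereocentre form together. The forward step needs a chiral acid that controls C2 and a dienophile that reacts ahead of the two prenyl olefins. It also needs a diene precursor with exactly one free ortho hydroxyl.

**8 to 7.** The aryl–CHO bond ortho to the only free phenol is cut. Both ortho positions of 7 are equivalent, so no regiochemical question arises. The forward formylation must be non-acidic.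

**7 to 6 to 3 and 4.** The O–Si bond and then the aryl–CH2 bond of the prenyl group are cut. The carbon between the two acetal oxygens of 3 is its most acidic ring position, and the silyl ether marks the oxygen that will become O1. The forward alkylation must take place at the primary carbon of 4.

**3 to 2 to 1.** Two O–CH2 acetal bonds and one O–Si bond are cut. This reduces the problem to desymmetrising the threefold-symmetric 1. The forward step must stop at mono-silylation.

**13 to 11 and 4.** The aryl–CH2 bond of the ring B prenyl group is cut at the carbon that carries bromine in 11. The halogen fixes the position beyond doubt. The forward step needs halogen–metal exchange to be faster than any reaction at the vinyl group.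

**11 to 10 to 9.** The vinyl C=C bond is traced to the aldehyde, and the two acetals to the catechol. Compound 9 already holds every ring B substituent in the right place.

## Other disconnections considered

**Alternative 1:** The cut is at the two aryl–prenyl bonds, C6–C1'' on ring A and C5'–C1''' on ring B, on an intact (S)-flavanone. (The ring B carbon is C3' if the catechol is numbered from the other side.) A1 is the 5-O- and 4'-O-(1,1-dimethylallyl) ether with methoxymethyl groups on O7 and O3'. Heating it, or treating it with Eu(fod)3, should cause two aromatic [3,3] shifts with allyl inversion to give A2, which needs only acetal removal.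

- In favour: both prenyl groups arrive in one reagent-free operation. The ethers dictate the regiochemistry, since O5 has C6 and O4' has C5' as the only free ortho carbon. No organolithium step is needed, and no prenyl olefin is present while the ring system is built.
- Against: the difficulty moves into A1. Four phenols of a flavanone must be told apart. A tertiary allyl group must be placed on the chelated, poorly nucleophilic 5-hydroxyl, under basic conditions that invite ring opening and racemisation. Tertiary allyl aryl ethers can also fragment to phenol and isoprene. The finished stereocentre is exposed to the heating.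
- Comparison: on regiocontrol at C6 the alternative is the equal of the chosen plan. On mechanism it is better, because the aromatic Claisen rearrangement is well understood and step 9 is untested. It leaves the C2 problem to a separate solution and needs a longer protecting-group sequence. The step count is therefore expected to be equal or higher, and the plan is less convergent.

**Alternative 2:** The cut is at C4a–C5, and ring A is built from non-aromatic carbons. In A3, an (S)-2-aryl-2,3-dihydropyran-4-one carries a 5-prenyl-dioxinone on a methylene at C8a. Heating expels acetone to give an acylketene. The nucleophilic C4a attacks the ketene carbon in a six-membered closure, and tautomerisation aromatises ring A to give A4.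

- In favour: C2 can be set beforehand by a well-precedented catalytic asymmetric hetero-Diels–Alder reaction of the ring B aldehyde with a siloxydiene. On this point the alternative is better than the chosen plan. The 6-prenyl pattern is written into the dioxinone, ring A needs no protecting groups (also better), and the key step is neutral and thermal.
- Against: A3 is a reactive polycarbonyl chain that takes many steps to assemble. Prenylation at C5 of a dioxinone is not routine. The ketene can be trapped at oxygen (the C4 carbonyl or the enolised side-chain ketone) instead of at C4a. The β-alkoxy ketone stereocentre may open on heating.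
- Comparison: both key steps are unproven on these substrates. The alternative has the firmer stereochemical basis and the chosen plan the shorter and more convergent precursor synthesis. On step economy the alternative is the worse of the two.

**Alternative 3:** The cut is at C3–C4. In A5 the ring B unit is bound to O1 as a 1-arylvinyl ether of the salicylaldehyde. [Rh(cod)2]BF4 with DTBM-SEGPHOS would insert into the aldehyde C–H bond and deliver hydride to C2 and the acyl group to C3, giving A6.

- In favour: the reaction is an isomerisation with no by-product. It gives C4 directly as the ketone, which saves the two oxidation-level steps that follow step 9 and is better than the chosen plan on that point. The free 5-hydroxyl can chelate the acyl rhodium species and suppress decarbonylation. Enantiofacial hydride delivery by monovalent rhodium–bisphosphine catalysts has close precedent, so enantiocontrol is arguably on firmer ground.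
- Against: A5 is a hindered enol ether that must be made, for example by ester methylenation, while the aldehyde is masked. The acyl group may add to the internal carbon and give a 2-aryl-2-methylbenzofuranone with a quaternary centre. Insertion into a 1,1-disubstituted olefin is slow, which favours decarbonylation.
- Comparison: the demand for differentiating the two ortho oxygens of ring A is equal in both plans. The alternative is more linear, because O1–C2 must exist before the key step. In the chosen plan the regiochemistry of ring closure is fixed electronically, which is its advantage, while its enantiocontrol is the less secure.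

Key step: step 9

Remarks on the chemistry (assumptions):
- Compound 9 is taken as a catalogue compound.
- The acid is used in step 9 as a single enantiomer. Which enantiomer gives 2S must be established, and both are available.
- The structures of 8, 13 and 17 were checked atom by atom against the target and needed no correction. Compound 8, named by lowest locants, is the same compound as 2-hydroxy-4,6-bis(methoxymethoxy)-5-prenylbenzaldehyde.
- The route to 8 and 13 is redesigned. The formyl group of 8 is introduced on the free phenol, not by lithiation beside a bulky silyl ether. The ring B prenyl group is introduced at a carbon marked by bromine.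

## Route

Step 1
Reactants: 1 phloroglucinol (benzene-1,3,5-triol)
Product: 2 5-[(triisopropylsilyl)oxy]benzene-1,3-diol
Conditions: 1 (3 equiv), TIPSCl (1 equiv), imidazole (1.2 equiv), DMF, 0 °C → rt
Reagents that add atoms: chlorotriisopropylsilane (TIPSCl), CC(C)[Si](Cl)(C(C)C)C(C)C
Why: Phenol silylation run with an excess of the cheap, water-soluble triol, so that mono-silylation should dominate per silyl chloride and surplus 1 is washed out with water; the bulky silyl group also slows a second silylation.

Step 2
Reactants: 2 5-[(triisopropylsilyl)oxy]benzene-1,3-diol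
Product: 3 [3,5-bis(methoxymethoxy)phenoxy]triisopropylsilane
Conditions: MOMCl (2.5 equiv), i-Pr2NEt (3.5 equiv), CH2Cl2, 0 °C → rt
Reagents that add atoms: chloromethyl methyl ether (MOMCl), COCCl
Why: O-alkylation of both phenols with an α-chloro ether under amine base; the aryl silyl ether is stable to these conditions.

Step 3
Reactants: 3 [3,5-bis(methoxymethoxy)phenoxy]triisopropylsilane; 4 prenyl bromide (1-bromo-3-methylbut-2-ene)
Product: 6 [3,5-bis(methoxymethoxy)-4-(3-methylbut-2-en-1-yl)phenoxy]triisopropylsilane, via aryllithium 5 (not isolated)
Conditions: n-BuLi (1.1 equiv), THF, 0 °C, 1 h; CuBr·SMe2 (10 mol%), 4 (1.3 equiv), −78 °C → rt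
Reagents that add atoms: prenyl bromide (4), CC(C)=CCBr
Why: Directed ortho-metalation at the carbon flanked by both methoxymethoxy groups (two cooperating chelating directors, while the bulky non-coordinating silyloxy group shields its own neighbours), then copper-catalysed allylic substitution at the primary carbon of 4 to give the linear prenyl arene.

Step 4
Reactants: 6 [3,5-bis(methoxymethoxy)-4-(3-methylbut-2-en-1-yl)phenoxy]triisopropylsilane
Product: 7 3,5-bis(methoxymethoxy)-4-(3-methylbut-2-en-1-yl)phenol
Conditions: Bu4NF (1.1 equiv), AcOH (1.1 equiv), THF, 0 °C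
Reagents that add atoms: none
Why: Fluoride-induced cleavage of the aryl silyl ether; acetic acid buffers the phenoxide, and the acetals and the olefin are inert.

Step 5
Reactants: 7 3,5-bis(methoxymethoxy)-4-(3-methylbut-2-en-1-yl)phenol
Product: 8 6-hydroxy-2,4-bis(methoxymethoxy)-3-(3-methylbut-2-en-1-yl)benzaldehyde
Conditions: MgCl2 (2 equiv), Et3N (4 equiv), (CH2O)n (6 equiv), THF, reflux; aq NH4Cl
Reagents that add atoms: paraformaldehyde (as formaldehyde), C=O
Why: Casnati–Skattebøl ortho-formylation: the magnesium phenoxide delivers formaldehyde to the ortho carbon and a second formaldehyde oxidises the resulting benzylic alkoxide by hydride transfer. The two ortho positions of 7 are equivalent, so one aldehyde should result, and the basic medium spares the acetals and the prenyl group.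

Step 6
Reactants: 9 3-bromo-4,5-dihydroxybenzaldehyde
Product: 10 3-bromo-4,5-bis(methoxymethoxy)benzaldehyde
Conditions: MOMCl (2.5 equiv), i-Pr2NEt (3.5 equiv), CH2Cl2, 0 °C → rt
Reagents that add atoms: chloromethyl methyl ether (MOMCl), COCCl
Why: Double O-alkylation of the catechol with an α-chloro ether; the aldehyde and the aryl bromide are untouched.

Step 7
Reactants: 10 3-bromo-4,5-bis(methoxymethoxy)benzaldehyde
Product: 11 1-bromo-5-ethenyl-2,3-bis(methoxymethoxy)benzene
Conditions: Ph3PCH3Br (1.3 equiv), KOt-Bu (1.25 equiv), THF, 0 °C → rt
Reagents that add atoms: methyltriphenylphosphonium bromide, C[P+](c1ccccc1)(c1ccccc1)c1ccccc1.[Br-]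
Why: Wittig methylenation of an aromatic aldehyde with the non-stabilised ylide; the aryl bromide and acetals are inert to it.

Step 8
Reactants: 11 1-bromo-5-ethenyl-2,3-bis(methoxymethoxy)benzene; 4 prenyl bromide (1-bromo-3-methylbut-2-ene)
Product: 13 5-ethenyl-1,2-bis(methoxymethoxy)-3-(3-methylbut-2-en-1-yl)benzene, via aryllithium 12 (not isolated)
Conditions: n-BuLi (1.05 equiv), THF, −78 °C, 15 min; CuBr·SMe2 (10 mol%), 4 (1.5 equiv), −78 → 0 °C
Reagents that add atoms: prenyl bromide (4), CC(C)=CCBr
Why: Bromine–lithium exchange at −78 °C is much faster than addition of butyllithium to the vinyl group, and the ortho-alkoxy aryllithium is chelated and stable; copper-catalysed allylic substitution at the primary carbon of 4 then gives the linear prenyl group exactly where the bromine stood.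

Step 9
Reactants: 8 6-hydroxy-2,4-bis(methoxymethoxy)-3-(3-methylbut-2-en-1-yl)benzaldehyde; 13 5-ethenyl-1,2-bis(methoxymethoxy)-3-(3-methylbut-2-en-1-yl)benzene; 14 trimethyl orthoformate
Product: 17 (2S,4S)-4-methoxy-5,7-bis(methoxymethoxy)-2-[3,4-bis(methoxymethoxy)-5-(3-methylbut-2-en-1-yl)phenyl]-6-(3-methylbut-2-en-1-yl)chromane, via dimethyl acetal 15 (not isolated), via ortho-quinone methide 16 (not isolated)
Conditions: 3,3'-bis(2,4,6-triisopropylphenyl)-1,1'-binaphthyl-2,2'-diyl hydrogen phosphate (10 mol%, as the enantiomer that gives 17), 14 (1.5 equiv), 13 (1.5 equiv), 5 Å MS, toluene, −20 °C → rt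
Reagents that add atoms: trimethyl orthoformate (14), COC(OC)OC
Why: Proposed new method: the phosphoric acid converts 8 and 14 into acetal 15 and then, by loss of methanol, into the O-protonated form of 16, a 2-hydroxybenzylic methoxycarbenium ion held as a hydrogen-bonded contact ion pair with the chiral phosphate; the terminal carbon of styrene 13 attacks C4 and the phenolic oxygen closes onto the developing benzylic cation at C2 while the phosphate takes back the proton, an asynchronous inverse-demand hetero-[4+2]. The closest known reaction types are the acid-catalysed cycloaddition of salicylaldehyde acetals with styrenes to 2,4-cis-4-alkoxyflavans and chiral phosphoric acid-controlled cycloadditions of ortho-quinone methides made from ortho-hydroxybenzyl alcohols; their combination on an alkoxy quinone methide with a simple styrene is the untested part. Ring C closes as a six-membered ring in the [4+2] sense, with O1=C8a–C4a=C4 as the four-atom unit and C3=C2 as the two-atom unit, and C3–C4 forms ahead of O1–C2. C2 is set in the O1–C2 bond formation, where the phosphate is bound to the O1–H and so sits beside the forming stereocentre, and its 2,4,6-triisopropylphenyl walls should leave one face open. C4 follows from the endo approach that places aryl and methoxy cis (4S); it is not needed later, but endo selectivity or direct catalyst control of the ring closure is required, because a trans adduct formed on the same quinone methide face would carry the opposite C2 configuration. Regiochemistry is electronic: C4 is the electrophilic end of the heterodiene and the styrene CH2 the nucleophilic end, because the cation that develops at C2 is stabilised by the para methoxymethoxy group. The styrene should outrun the two prenyl olefins because it offers an unsubstituted terminus and a para-oxygen-stabilised benzylic cation, whereas a prenyl group must bond through its substituted internal carbon to the doubly ortho-flanked C4; Friedel–Crafts attack by ring A is held back because its only free position lies between two oxygens. Only the C8a hydroxyl is free, so O1 can come from no other oxygen and the prenyl group ends at C6; sieves that take up methanol pull the acetal towards the ion pair at a temperature where the MOM ethers should not exchange.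

Step 10
Reactants: 17 (2S,4S)-4-methoxy-5,7-bis(methoxymethoxy)-2-[3,4-bis(methoxymethoxy)-5-(3-methylbut-2-en-1-yl)phenyl]-6-(3-methylbut-2-en-1-yl)chromane
Product: 18 (2S)-5,7-bis(methoxymethoxy)-2-[3,4-bis(methoxymethoxy)-5-(3-methylbut-2-en-1-yl)phenyl]-6-(3-methylbut-2-en-1-yl)chroman-4-ol (C4 epimers; 4S expected to dominate)
Conditions: pyridinium p-toluenesulfonate (0.2 equiv), THF/H2O (4:1), 0.02 M, rt
Reagents that add atoms: water, O
Why: SN1 exchange at a benzylic ether whose cation is stabilised by O1, O5 and O7, so it should ionise far more readily than the phenolic acetals hydrolyse; the large excess of water traps the cation and high dilution disfavours bimolecular arylation. C2 is not involved and the C4 epimer ratio is irrelevant.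

Step 11
Reactants: 18 (2S)-5,7-bis(methoxymethoxy)-2-[3,4-bis(methoxymethoxy)-5-(3-methylbut-2-en-1-yl)phenyl]-6-(3-methylbut-2-en-1-yl)chroman-4-ol
Product: 19 (2S)-5,7-bis(methoxymethoxy)-2-[3,4-bis(methoxymethoxy)-5-(3-methylbut-2-en-1-yl)phenyl]-6-(3-methylbut-2-en-1-yl)-2,3-dihydro-4H-chromen-4-one
Conditions: Dess–Martin periodinane (1.3 equiv), pyridine (3 equiv), CH2Cl2, 0 °C → rt
Reagents that add atoms: none
Why: Dess–Martin oxidation of a secondary benzylic alcohol to the aryl ketone; pyridine buffers the acetic acid so that neither the C4 alcohol ionises nor the acetals cleave, and the olefins are inert to the reagent. Both C4 epimers converge on one ketone and C2 is untouched.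

Step 12
Reactants: 19 (2S)-5,7-bis(methoxymethoxy)-2-[3,4-bis(methoxymethoxy)-5-(3-methylbut-2-en-1-yl)phenyl]-6-(3-methylbut-2-en-1-yl)-2,3-dihydro-4H-chromen-4-one
Product: 20 (2S)-2-[3,4-dihydroxy-5-(3-methylbut-2-en-1-yl)phenyl]-5,7-dihydroxy-6-(3-methylbut-2-en-1-yl)-2,3-dihydro-4H-chromen-4-one (CNP0117506.1)
Conditions: HCl (1.25 M in MeOH), rt → 40 °C, monitored; NaHCO3 quench
Reagents that add atoms: none
Why: Acid-catalysed acetal exchange of the four methoxymethyl ethers with methanol, the standard unmasking of prenylated polyphenols. The flavanone stereocentre is configurationally stable in acid, since ring opening to the chalcone is a base-mediated process, and short exposure at mild temperature should leave the prenyl olefins intact.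

## Compound list

1 | phloroglucinol (benzene-1,3,5-triol) | Oc1cc(O)cc(O)c1 | starting material
2 | 5-[(triisopropylsilyl)oxy]benzene-1,3-diol | CC(C)[Si](Oc1cc(O)cc(O)c1)(C(C)C)C(C)C | intermediate
3 | [3,5-bis(methoxymethoxy)phenoxy]triisopropylsilane | COCOc1cc(OCOC)cc(O[Si](C(C)C)(C(C)C)C(C)C)c1 | intermediate
4 | prenyl bromide (1-bromo-3-methylbut-2-ene) | CC(C)=CCBr | starting material
5 | [2,6-bis(methoxymethoxy)-4-(triisopropylsilyloxy)phenyl]lithium | [Li]c1c(OCOC)cc(O[Si](C(C)C)(C(C)C)C(C)C)cc1OCOC | intermediate (not isolated)
6 | [3,5-bis(methoxymethoxy)-4-(3-methylbut-2-en-1-yl)phenoxy]triisopropylsilane | COCOc1cc(O[Si](C(C)C)(C(C)C)C(C)C)cc(OCOC)c1CC=C(C)C | intermediate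
7 | 3,5-bis(methoxymethoxy)-4-(3-methylbut-2-en-1-yl)phenol | COCOc1cc(O)cc(OCOC)c1CC=C(C)C | intermediate
8 | 6-hydroxy-2,4-bis(methoxymethoxy)-3-(3-methylbut-2-en-1-yl)benzaldehyde | O=Cc1c(O)cc(OCOC)c(CC=C(C)C)c1OCOC | intermediate
9 | 3-bromo-4,5-dihydroxybenzaldehyde | O=Cc1cc(O)c(O)c(Br)c1 | starting material
10 | 3-bromo-4,5-bis(methoxymethoxy)benzaldehyde | O=Cc1cc(Br)c(OCOC)c(OCOC)c1 | intermediate
11 | 1-bromo-5-ethenyl-2,3-bis(methoxymethoxy)benzene | C=Cc1cc(Br)c(OCOC)c(OCOC)c1 | intermediate
12 | [5-ethenyl-2,3-bis(methoxymethoxy)phenyl]lithium | [Li]c1cc(C=C)cc(OCOC)c1OCOC | intermediate (not isolated)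
13 | 5-ethenyl-1,2-bis(methoxymethoxy)-3-(3-methylbut-2-en-1-yl)benzene | C=Cc1cc(CC=C(C)C)c(OCOC)c(OCOC)c1 | intermediate
14 | trimethyl orthoformate | COC(OC)OC | starting material
15 | 2-(dimethoxymethyl)-3,5-bis(methoxymethoxy)-4-(3-methylbut-2-en-1-yl)phenol | COC(OC)c1c(O)cc(OCOC)c(CC=C(C)C)c1OCOC | intermediate (not isolated)
16 | 6-(methoxymethylidene)-3,5-bis(methoxymethoxy)-4-(3-methylbut-2-en-1-yl)cyclohexa-2,4-dien-1-one (double-bond geometry not fixed; reacts as its O-protonated ion pair) | COC=C1C(=O)C=C(OCOC)C(CC=C(C)C)=C1OCOC | intermediate (not isolated)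
17 | (2S,4S)-4-methoxy-5,7-bis(methoxymethoxy)-2-[3,4-bis(methoxymethoxy)-5-(3-methylbut-2-en-1-yl)phenyl]-6-(3-methylbut-2-en-1-yl)chromane | CC(C)=CCc1cc([C@@H]2C[C@H](OC)c3c(cc(OCOC)c(CC=C(C)C)c3OCOC)O2)cc(OCOC)c1OCOC | intermediate
18 | (2S)-5,7-bis(methoxymethoxy)-2-[3,4-bis(methoxymethoxy)-5-(3-methylbut-2-en-1-yl)phenyl]-6-(3-methylbut-2-en-1-yl)chroman-4-ol (C4 epimers) | CC(C)=CCc1cc([C@@H]2CC(O)c3c(cc(OCOC)c(CC=C(C)C)c3OCOC)O2)cc(OCOC)c1OCOC | intermediate
19 | (2S)-5,7-bis(methoxymethoxy)-2-[3,4-bis(methoxymethoxy)-5-(3-methylbut-2-en-1-yl)phenyl]-6-(3-methylbut-2-en-1-yl)-2,3-dihydro-4H-chromen-4-one | CC(C)=CCc1cc([C@@H]2CC(=O)c3c(cc(OCOC)c(CC=C(C)C)c3OCOC)O2)cc(OCOC)c1OCOC | intermediate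
20 | (2S)-2-[3,4-dihydroxy-5-(3-methylbut-2-en-1-yl)phenyl]-5,7-dihydroxy-6-(3-methylbut-2-en-1-yl)-2,3-dihydro-4H-chromen-4-one | CC(C)=CCc1cc([C@@H]2CC(=O)c3c(cc(O)c(CC=C(C)C)c3O)O2)cc(O)c1O | target

## Step count and least certain steps

Total: 12 steps. Longest linear sequence: 9 steps (steps 1–5 and 9–12). The ring B branch (steps 6–8) has 3 steps.

**Step 9 (key step).** Three things may go wrong:
- The chiral anion may give poor facial selectivity in the ring closure, or incomplete endo control may erode the C2 purity.
- The cation may be captured by ring A of the acetal or of the product, leading to oligomers.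
- The methoxymethyl ethers may exchange in the presence of acid and methanol.

Fallback, known chemistry only, from 8 and 10 back to 19: the chalcone route with kinetic resolution.
- Aldehyde 8 with MeMgBr (THF, 0 °C) should give the carbinol 2-(1-hydroxyethyl)-3,5-bis(methoxymethoxy)-4-(3-methylbut-2-en-1-yl)phenol F1. Oxidation of the crude material (MnO2, CH2Cl2) should give the acetophenone 1-[6-hydroxy-2,4-bis(methoxymethoxy)-3-(3-methylbut-2-en-1-yl)phenyl]ethan-1-one F2.
- Bromide 10 would be coupled with tributyl(3-methylbut-2-en-1-yl)stannane (Pd(PPh3)4, DMF, 90 °C; Stille coupling at the unsubstituted allyl terminus) to give 3,4-bis(methoxymethoxy)-5-(3-methylbut-2-en-1-yl)benzaldehyde F3.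
- Claisen–Schmidt condensation of F2 and F3 (KOH, EtOH, rt) should give the (E)-2'-hydroxychalcone F4.
- NaOAc in refluxing EtOH should close F4 by oxa-Michael addition to the racemic flavanone F5. Its single free hydroxyl again secures the 6-prenyl pattern.
- Kinetic resolution by asymmetric transfer hydrogenation (RuCl(p-cymene)[(R,R)-TsDPEN], HCO2H/Et3N, EtOAc, rt, stopped near half conversion) is expected to reduce the 2R ketone to the cis alcohol (2R,4R)-flavan-4-ol F6. The unreacted (S)-ketone is 19 and rejoins the route before step 12. Which catalyst enantiomer leaves the 2S ketone must be confirmed.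

**Step 10.** The C4 cation may lose a proton from C3 to give the flav-3-ene. It may arylate C8 of a second molecule, or a methoxymethyl group may be lost with it. The cause is that the same ionisation that exchanges methoxy for hydroxyl opens these paths.
Fallback from 17 directly to 19, bypassing 18 and step 11: oxidative cleavage of the benzylic methyl ether with DDQ (CH2Cl2/pH 7 buffer, 0 °C). Hydride abstraction from the well-aligned C4–H should give the oxocarbenium ion, which water converts into the ketone with loss of methanol. No new compound is formed on the way.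

**Step 12.** Protic acid may add the freed 5-, 7- or 4'-hydroxyl across the neighbouring prenyl olefin to close a dimethylchroman ring, or may add HCl or methanol to the olefin. The cause is that the phenols are unmasked under the conditions that activate the olefin.
Fallback from 19 to 20: a non-protic exchange of acetal for silyl. Me3SiOTf with 2,2'-bipyridyl (CH2Cl2, 0 °C) should convert the four aryl methoxymethyl ethers into the tetrakis(trimethylsilyl) ether F7. F7 is not purified; it is hydrolysed with water or K2CO3/MeOH at 0 °C to 20.

**Step 8.** Butyllithium or the aryllithium may add to the vinyl group and start anionic oligomerisation. Some allylation may also occur at the tertiary terminus of 4, giving a reverse prenyl group.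
Fallback from 11 to 13: Stille coupling of 11 with tributyl(3-methylbut-2-en-1-yl)stannane (Pd(PPh3)4, DMF, 80 °C). This replaces the organolithium by a zerovalent palladium cycle and forms no new intermediate.

**Step 5.** Formylation may be sluggish at a position flanked by a methoxymethoxy group. Magnesium chelation at reflux may also remove the acetal next to the new aldehyde.
Fallback from 7 to 8:
- Phenol 7 is protected with ethyl vinyl ether (pyridinium p-toluenesulfonate, CH2Cl2) as the 1-ethoxyethyl ether 1-(1-ethoxyethoxy)-3,5-bis(methoxymethoxy)-4-(3-methylbut-2-en-1-yl)benzene F8.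
- Directed ortho-metalation between the two acetal oxygens (n-BuLi, THF, 0 °C) and a DMF quench should give 6-(1-ethoxyethoxy)-2,4-bis(methoxymethoxy)-3-(3-methylbut-2-en-1-yl)benzaldehyde F9.
- Pyridinium p-toluenesulfonate in MeOH at rt should remove the more labile ethoxyethyl group selectively and give 8.

## Further compounds

F1 | step 9 | 2-(1-hydroxyethyl)-3,5-bis(methoxymethoxy)-4-(3-methylbut-2-en-1-yl)phenol (racemic) | CC(O)c1c(O)cc(OCOC)c(CC=C(C)C)c1OCOC
F2 | step 9 | 1-[6-hydroxy-2,4-bis(methoxymethoxy)-3-(3-methylbut-2-en-1-yl)phenyl]ethan-1-one | CC(=O)c1c(O)cc(OCOC)c(CC=C(C)C)c1OCOC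
F3 | step 9 | 3,4-bis(methoxymethoxy)-5-(3-methylbut-2-en-1-yl)benzaldehyde | O=Cc1cc(CC=C(C)C)c(OCOC)c(OCOC)c1
F4 | step 9 | (E)-1-[6-hydroxy-2,4-bis(methoxymethoxy)-3-(3-methylbut-2-en-1-yl)phenyl]-3-[3,4-bis(methoxymethoxy)-5-(3-methylbut-2-en-1-yl)phenyl]prop-2-en-1-one | COCOc1cc(O)c(C(=O)/C=C/c2cc(CC=C(C)C)c(OCOC)c(OCOC)c2)c(OCOC)c1CC=C(C)C
F5 | step 9 | racemic 5,7-bis(methoxymethoxy)-2-[3,4-bis(methoxymethoxy)-5-(3-methylbut-2-en-1-yl)phenyl]-6-(3-methylbut-2-en-1-yl)-2,3-dihydro-4H-chromen-4-one | CC(C)=CCc1cc(C2CC(=O)c3c(cc(OCOC)c(CC=C(C)C)c3OCOC)O2)cc(OCOC)c1OCOC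
F6 | step 9 | (2R,4R)-5,7-bis(methoxymethoxy)-2-[3,4-bis(methoxymethoxy)-5-(3-methylbut-2-en-1-yl)phenyl]-6-(3-methylbut-2-en-1-yl)chroman-4-ol | CC(C)=CCc1cc([C@H]2C[C@@H](O)c3c(cc(OCOC)c(CC=C(C)C)c3OCOC)O2)cc(OCOC)c1OCOC
F0 | step 10 | none | none
F7 | step 12 | (2S)-2-[3,4-bis(trimethylsilyloxy)-5-(3-methylbut-2-en-1-yl)phenyl]-6-(3-methylbut-2-en-1-yl)-5,7-bis(trimethylsilyloxy)-2,3-dihydro-4H-chromen-4-one | CC(C)=CCc1cc([C@@H]2CC(=O)c3c(cc(O[Si](C)(C)C)c(CC=C(C)C)c3O[Si](C)(C)C)O2)cc(O[Si](C)(C)C)c1O[Si](C)(C)C
F0 | step 8 | none | none
F8 | step 5 | 1-(1-ethoxyethoxy)-3,5-bis(methoxymethoxy)-4-(3-methylbut-2-en-1-yl)benzene (racemic acetal) | CCOC(C)Oc1cc(OCOC)c(CC=C(C)C)c(OCOC)c1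
F9 | step 5 | 6-(1-ethoxyethoxy)-2,4-bis(methoxymethoxy)-3-(3-methylbut-2-en-1-yl)benzaldehyde (racemic acetal) | CCOC(C)Oc1cc(OCOC)c(CC=C(C)C)c(OCOC)c1C=O
A1 | alternative 1 | (2S)-7-(methoxymethoxy)-2-{3-(methoxymethoxy)-4-[(2-methylbut-3-en-2-yl)oxy]phenyl}-5-[(2-methylbut-3-en-2-yl)oxy]-2,3-dihydro-4H-chromen-4-one | C=CC(C)(C)Oc1ccc(cc1OCOC)[C@@H]2CC(=O)c3c(OC(C)(C)C=C)cc(OCOC)cc3O2
A2 | alternative 1 | (2S)-5-hydroxy-2-[4-hydroxy-3-(methoxymethoxy)-5-(3-methylbut-2-en-1-yl)phenyl]-7-(methoxymethoxy)-6-(3-methylbut-2-en-1-yl)-2,3-dihydro-4H-chromen-4-one | CC(C)=CCc1cc([C@@H]2CC(=O)c3c(cc(OCOC)c(CC=C(C)C)c3O)O2)cc(OCOC)c1O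
A3 | alternative 2 | (2S)-2-[3,4-bis(methoxymethoxy)-5-(3-methylbut-2-en-1-yl)phenyl]-6-{[2,2-dimethyl-5-(3-methylbut-2-en-1-yl)-4-oxo-4H-1,3-dioxin-6-yl]methyl}-2,3-dihydro-4H-pyran-4-one | CC(C)=CCC1=C(CC2=CC(=O)C[C@@H](c3cc(CC=C(C)C)c(OCOC)c(OCOC)c3)O2)OC(C)(C)OC1=O
A4 | alternative 2 | (2S)-2-[3,4-bis(methoxymethoxy)-5-(3-methylbut-2-en-1-yl)phenyl]-5,7-dihydroxy-6-(3-methylbut-2-en-1-yl)-2,3-dihydro-4H-chromen-4-one | CC(C)=CCc1cc([C@@H]2CC(=O)c3c(cc(O)c(CC=C(C)C)c3O)O2)cc(OCOC)c1OCOC
A5 | alternative 3 | 2-({1-[3,4-bis(methoxymethoxy)-5-(3-methylbut-2-en-1-yl)phenyl]ethenyl}oxy)-6-hydroxy-4-(methoxymethoxy)-5-(3-methylbut-2-en-1-yl)benzaldehyde | C=C(Oc1cc(OCOC)c(CC=C(C)C)c(O)c1C=O)c1cc(CC=C(C)C)c(OCOC)c(OCOC)c1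
A6 | alternative 3 | (2S)-2-[3,4-bis(methoxymethoxy)-5-(3-methylbut-2-en-1-yl)phenyl]-5-hydroxy-7-(methoxymethoxy)-6-(3-methylbut-2-en-1-yl)-2,3-dihydro-4H-chromen-4-one | CC(C)=CCc1cc([C@@H]2CC(=O)c3c(cc(OCOC)c(CC=C(C)C)c3O)O2)cc(OCOC)c1OCOC
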